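**Retrosynthetic overview**

1. Target 39 comes from 38 by MgBr2 removal of the C6 benzyl ether and the pyranone methoxymethyl group. The C5 acyl group comes from magnesium-phenoxide-directed acylation of phenol 34 with (R)-2-methylbutanoyl chloride 36.
2. Ring B (O1–C2 bond) is closed on the C7a hydroxyl by 5-exo opening of the (S)-epoxide of the C3a prenyl group. Dehydration then gives the isopropenyl group.
3. The strategy rests on ring A, whose ring atoms alternate oxygen (C4, C6, C7a) and carbon (C3a, C5, C7) substituents. Benzannulation of cyclobutenone 17 with siloxyalkyne 22 forms C3a–C7a and C4–C5 and delivers O4 as silyl ether, O6 as benzyl ether and O7a as the only free hydroxyl.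
4. Cyclobutenone 17 comes from the ketene of pyranonylpropanoic acid 10 and benzyloxyethyne 14. The pyranone comes from 3-pentanone and malonyl dichloride, and 22 from ethyl 4-methylpent-3-enoate by ynolate silylation.
5. Ring order: pyranone ring, then ring A (the cyclobutenone is consumed), then ring B.

Key step: step 10

Remark: ring A is numbered as in the 2,3-dihydrobenzofuran of the target (C3a, C4 to C7, C7a); cyclobutenone 17 is carried as the racemate because its only stereocentre is destroyed in the key step, and the pyranone oxygen is masked as a methoxymethyl ether so that the last deprotection needs neither hydrogenation nor a boron halide in the presence of the isopropenyl group.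

**Route**

Step 1
Reactants: 1 3-pentanone; 2 malonyl dichloride
Product: 4 6-ethyl-4-hydroxy-5-methyl-2H-pyran-2-one, via 4-methyl-3,5-dioxoheptanoyl chloride 3 (not isolated)
Conditions: 2 added to excess 1 (neat), rt then 40 °C
Reagents that add atoms: none
Why: C-acylation of the ketone enol by one acid chloride group and lactonisation of the resulting enol onto the second is the known condensation of ketones with malonyl dichloride to 4-hydroxy-2-pyranones, and it places ethyl on C6 and methyl on C5.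

Step 2
Reactants: 4 6-ethyl-4-hydroxy-5-methyl-2H-pyran-2-one
Product: 5 6-ethyl-4-hydroxy-5-methyl-3-(prop-2-en-1-yl)-2H-pyran-2-one
Conditions: allyl methyl carbonate (0.95 equiv), Pd(PPh3)4 (2 mol%), THF, rt to 50 °C
Reagents that add atoms: allyl methyl carbonate, C=CCOC(=O)OC
Why: Tsuji–Trost allylation of the acidic pyranone through the π-allyl complex formed from zerovalent palladium should end at the C3-allyl compound, because any O-allyl ether is ionised again, and the slight deficit of carbonate limits double allylation.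

Step 3
Reactants: 5 6-ethyl-4-hydroxy-5-methyl-3-(prop-2-en-1-yl)-2H-pyran-2-one
Product: 6 6-ethyl-4-(methoxymethoxy)-5-methyl-3-(prop-2-en-1-yl)-2H-pyran-2-one
Conditions: MOMCl, i-Pr2NEt, CH2Cl2, 0 °C to rt
Reagents that add atoms: chloromethyl methyl ether, COCCl
Why: Williamson-type O-alkylation of the acidic 4-hydroxyl (C3 is blocked) gives the 4-alkoxy-2-pyranone and masks the enol for the acid chloride and ketene chemistry that follows.

Step 4
Reactants: 6 6-ethyl-4-(methoxymethoxy)-5-methyl-3-(prop-2-en-1-yl)-2H-pyran-2-one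
Product: 8 6-ethyl-3-(3-hydroxypropyl)-4-(methoxymethoxy)-5-methyl-2H-pyran-2-one, via B-alkyl-9-borabicyclononane 7 (not isolated)
Conditions: 9-BBN, THF, 0 °C to rt; then NaBO3·4H2O, H2O, rt
Reagents that add atoms: sodium perborate, [Na+].[Na+].O[B-]1(O)OO[B-](O)(O)OO1
Why: Anti-Markovnikov hydroboration–oxidation of the terminal alkene with a borane that leaves the pyranone untouched, and perborate in place of alkaline peroxide spares the lactone.

Step 5
Reactants: 8 6-ethyl-3-(3-hydroxypropyl)-4-(methoxymethoxy)-5-methyl-2H-pyran-2-one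
Product: 10 3-[6-ethyl-4-(methoxymethoxy)-5-methyl-2-oxo-2H-pyran-3-yl]propanoic acid, via aldehyde 9 (not isolated)
Conditions: TEMPO (cat.), NaClO2, NaOCl (cat.), MeCN/phosphate buffer pH 6.7, 35 °C
Reagents that add atoms: sodium chlorite, [Na+].[O-]Cl=O
Why: TEMPO-catalysed chlorite oxidation takes the primary alcohol through the aldehyde to the acid at near-neutral pH, which the acetal and the fully substituted pyranone should tolerate.

Step 6
Reactants: 11 benzyl alcohol
Product: 14 (benzyloxy)ethyne, via benzyl 1,2-dichlorovinyl ether 12 (not isolated), via lithium benzyloxyacetylide 13 (not isolated)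
Conditions: KH, THF, 0 °C; Cl2C=CHCl, −50 °C to rt; n-BuLi, −78 to −40 °C; MeOH, −78 °C; kept cold and used at once
Reagents that add atoms: trichloroethylene, ClC=C(Cl)Cl
Why: The one-pot ynol ether synthesis from an alkoxide and trichloroethylene (addition to dichloroacetylene formed in situ, elimination, chlorine–lithium exchange, protonation) is general for primary alcohols, and the ether is handled below room temperature because benzyl ynol ethers rearrange on warming.

Step 7
Reactants: 10 3-[6-ethyl-4-(methoxymethoxy)-5-methyl-2-oxo-2H-pyran-3-yl]propanoic acid; 14 (benzyloxy)ethyne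
Product: 17 racemic 3-(benzyloxy)-4-{[6-ethyl-4-(methoxymethoxy)-5-methyl-2-oxo-2H-pyran-3-yl]methyl}cyclobut-2-en-1-one, via acid chloride 15 (not isolated), via ketene 16 (not isolated)
Conditions: 1-chloro-N,N,2-trimethylprop-1-en-1-amine, CH2Cl2, 0 °C to rt; then added over 4 h to 14 (3 equiv) and Et3N (1.5 equiv), THF/CH2Cl2, 0 °C to rt
Reagents that add atoms: none
Why: Neutral acid chloride formation keeps the acetal, and dehydrochlorination gives the aldoketene, whose [2+2] cycloaddition with the alkoxyalkyne (ketene carbonyl carbon to the terminal alkyne carbon) is the standard entry to 3-alkoxy-4-alkylcyclobutenones; slow addition and excess alkyne work against ketene dimerisation.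

Step 8
Reactants: 18 4-methylpent-3-enoic acid
Product: 19 ethyl 4-methylpent-3-enoate
Conditions: EtI, K2CO3, DMF, rt
Reagents that add atoms: iodoethane, CCI
Why: Carboxylate O-alkylation esterifies without acid, which would lactonise or isomerise this β,γ-unsaturated acid.

Step 9
Reactants: 19 ethyl 4-methylpent-3-enoate
Product: 22 triisopropyl[(5-methylhex-4-en-1-yn-1-yl)oxy]silane, via lithium dibromoenolate 20 (not isolated), via lithium ynolate 21 (not isolated)
Conditions: CH2Br2, lithium 2,2,6,6-tetramethylpiperidide, THF, −78 °C; n-BuLi, −78 to 0 °C; i-Pr3SiCl, −78 °C to rt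
Reagents that add atoms: dibromomethane, BrCBr; chlorotriisopropylsilane, CC(C)[Si](Cl)(C(C)C)C(C)C
Why: Under Kowalski ester homologation conditions the ester adds LiCHBr2, bromine–lithium exchange and 1,2-shift give the ynolate, and the bulky silyl chloride traps it on oxygen to give the siloxyalkyne.

Step 10
Reactants: 17 racemic 3-(benzyloxy)-4-{[6-ethyl-4-(methoxymethoxy)-5-methyl-2-oxo-2H-pyran-3-yl]methyl}cyclobut-2-en-1-one; 22 triisopropyl[(5-methylhex-4-en-1-yn-1-yl)oxy]silane
Product: 27 3-{[6-(benzyloxy)-2-hydroxy-3-(3-methylbut-2-en-1-yl)-4-(triisopropylsilyloxy)phenyl]methyl}-6-ethyl-4-(methoxymethoxy)-5-methyl-2H-pyran-2-one, via vinylketene 23 (not isolated), via 4-vinylcyclobutenone 24 (not isolated), via dienylketene 25 (not isolated), via cyclohexadienone 26 (not isolated)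
Conditions: 22 (1.5 equiv), degassed toluene, 80 °C then 110 °C
Reagents that add atoms: none
Why: Heating opens 17 by conrotatory 4π electrocyclic ring opening (strain release) to vinylketene 23, and the alkyne carbon of 22 remote from oxygen attacks the ketene carbon in a regioselective [2+2] cycloaddition to give 4-vinylcyclobutenone 24. A second 4π opening gives dienylketene 25, which closes ring A by 6π electrocyclisation (remaking the C7–C7a bond) to cyclohexadienone 26 and tautomerises to phenol 27, so that C3a–C7a and C4–C5 are the new skeletal bonds. The closest known reaction is the Danheiser benzannulation of cyclobutenones with triisopropylsiloxyalkynes to resorcinol monosilyl ethers. No stereocentre is formed, and the stereocentre of racemic 17 is erased. The selectivity needed is regiochemical and is fixed by the polarity of the ynol ether toward the ketene, which puts the silyloxy group on C4 next to the prenyl-bearing C3a, leaves the former ketene oxygen as the only free hydroxyl on C7a, and relies on the hydrogen at C4 of 17 for the final tautomerisation. Excess alkyne and moderate dilution should keep the vinylketene from being captured by the phenol formed.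

Step 11
Reactants: 27 3-{[6-(benzyloxy)-2-hydroxy-3-(3-methylbut-2-en-1-yl)-4-(triisopropylsilyloxy)phenyl]methyl}-6-ethyl-4-(methoxymethoxy)-5-methyl-2H-pyran-2-one
Product: 28 3-(benzyloxy)-2-{[6-ethyl-4-(methoxymethoxy)-5-methyl-2-oxo-2H-pyran-3-yl]methyl}-6-(3-methylbut-2-en-1-yl)-5-(triisopropylsilyloxy)phenyl acetate
Conditions: Ac2O, Et3N, DMAP (cat.), CH2Cl2, rt
Reagents that add atoms: acetic anhydride, CC(=O)OC(C)=O
Why: DMAP-catalysed acetylation of the single free phenol shields it from the dioxirane oxidant of the next step.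

Step 12
Reactants: 28 3-(benzyloxy)-2-{[6-ethyl-4-(methoxymethoxy)-5-methyl-2-oxo-2H-pyran-3-yl]methyl}-6-(3-methylbut-2-en-1-yl)-5-(triisopropylsilyloxy)phenyl acetate
Product: 29 3-(benzyloxy)-6-{[(2S)-3,3-dimethyloxiran-2-yl]methyl}-2-{[6-ethyl-4-(methoxymethoxy)-5-methyl-2-oxo-2H-pyran-3-yl]methyl}-5-(triisopropylsilyloxy)phenyl acetate
Conditions: L-series enantiomer of the fructose-derived Shi ketone (1,2:4,5-di-O-isopropylidene-β-L-erythro-2,3-hexodiulo-2,6-pyranose, 30 mol%), KHSO5 (as 2KHSO5·KHSO4·K2SO4), K2CO3, Bu4NHSO4 (cat.), MeCN/dimethoxymethane/aq. Na2B4O7 buffer (pH about 10.5), 0 °C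
Reagents that add atoms: potassium peroxymonosulfate, [K+].[O-]S(=O)(=O)OO
Why: Shi epoxidation of the isolated trisubstituted alkene through the spiro transition state should set the (S)-epoxide with the L-series ketone (the D-fructose-derived ketone gives the (R)-epoxide with 3,3-dimethylallyl groups), and the conjugated, fully substituted pyranone is much less reactive toward the dioxirane.

Step 13
Reactants: 29 3-(benzyloxy)-6-{[(2S)-3,3-dimethyloxiran-2-yl]methyl}-2-{[6-ethyl-4-(methoxymethoxy)-5-methyl-2-oxo-2H-pyran-3-yl]methyl}-5-(triisopropylsilyloxy)phenyl acetate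
Product: 31 3-{[(2R)-6-(benzyloxy)-2-(2-hydroxypropan-2-yl)-4-(triisopropylsilyloxy)-2,3-dihydro-1-benzofuran-7-yl]methyl}-6-ethyl-4-(methoxymethoxy)-5-methyl-2H-pyran-2-one, via phenol epoxide 30 (not isolated)
Conditions: K2CO3, MeOH/THF, 0 °C to rt
Reagents that add atoms: none
Why: Methanolysis of the aryl acetate frees the C7a phenoxide, which opens the epoxide at its secondary carbon by 5-exo-tet SN2 attack with inversion, so the (S)-epoxide carbon becomes (R)-C2 and ring B is closed, while the still silylated C4 oxygen cannot compete.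

Step 14
Reactants: 31 3-{[(2R)-6-(benzyloxy)-2-(2-hydroxypropan-2-yl)-4-(triisopropylsilyloxy)-2,3-dihydro-1-benzofuran-7-yl]methyl}-6-ethyl-4-(methoxymethoxy)-5-methyl-2H-pyran-2-one
Product: 33 3-{[(2R)-6-(benzyloxy)-2-(prop-1-en-2-yl)-4-(triisopropylsilyloxy)-2,3-dihydro-1-benzofuran-7-yl]methyl}-6-ethyl-4-(methoxymethoxy)-5-methyl-2H-pyran-2-one, via sulfamate ester 32 (not isolated)
Conditions: methyl N-(triethylammoniosulfonyl)carbamate, toluene, 60 °C
Reagents that add atoms: none
Why: Burgess dehydration of the tertiary alcohol by syn elimination of its sulfamate ester should favour the isopropenyl group, since six methyl hydrogens compete with the single hydrogen on the oxygen-bearing C2, and it leaves the C2 stereocentre untouched.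

Step 15
Reactants: 33 3-{[(2R)-6-(benzyloxy)-2-(prop-1-en-2-yl)-4-(triisopropylsilyloxy)-2,3-dihydro-1-benzofuran-7-yl]methyl}-6-ethyl-4-(methoxymethoxy)-5-methyl-2H-pyran-2-one
Product: 34 3-{[(2R)-6-(benzyloxy)-4-hydroxy-2-(prop-1-en-2-yl)-2,3-dihydro-1-benzofuran-7-yl]methyl}-6-ethyl-4-(methoxymethoxy)-5-methyl-2H-pyran-2-one
Conditions: Bu4NF, THF, 0 °C; aq. NH4Cl work-up
Reagents that add atoms: none
Why: Fluoride cleavage of the aryl silyl ether frees the C4 phenol under conditions that leave the benzyl ether, the acetal and the alkene alone.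

Step 16
Reactants: 35 (R)-2-methylbutanoic acid
Product: 36 (R)-2-methylbutanoyl chloride
Conditions: (COCl)2, DMF (cat.), CH2Cl2, 0 °C to rt; volatiles removed, used crude
Reagents that add atoms: oxalyl chloride, ClC(=O)C(=O)Cl
Why: Vilsmeier-type activation makes the acid chloride without an amine base, so no ketene forms and the α-stereocentre should keep its configuration.

Step 17
Reactants: 34 3-{[(2R)-6-(benzyloxy)-4-hydroxy-2-(prop-1-en-2-yl)-2,3-dihydro-1-benzofuran-7-yl]methyl}-6-ethyl-4-(methoxymethoxy)-5-methyl-2H-pyran-2-one; 36 (R)-2-methylbutanoyl chloride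
Product: 38 3-{[(2R)-6-(benzyloxy)-4-hydroxy-5-[(2R)-2-methylbutanoyl]-2-(prop-1-en-2-yl)-2,3-dihydro-1-benzofuran-7-yl]methyl}-6-ethyl-4-(methoxymethoxy)-5-methyl-2H-pyran-2-one, via bromomagnesium phenoxide 37 (not isolated)
Conditions: EtMgBr (1.0 equiv), Et2O/toluene, 0 °C; then 36 (1.2 equiv), 2,6-di-tert-butyl-4-methylpyridine, toluene, 0 °C to rt; cold dilute HCl work-up
Reagents that add atoms: none
Why: Template ortho C-acylation of a bromomagnesium phenoxide by an acid chloride in a non-coordinating solvent (a coordinated Friedel–Crafts acylation) should deliver the acyl group to C5, the only free ring carbon, without a strong Lewis or Brønsted acid that would attack the isopropenyl allylic ether, and the hindered pyridine takes up HCl without forming a ketene, so the (R)-centre is kept.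

Step 18
Reactants: 38 3-{[(2R)-6-(benzyloxy)-4-hydroxy-5-[(2R)-2-methylbutanoyl]-2-(prop-1-en-2-yl)-2,3-dihydro-1-benzofuran-7-yl]methyl}-6-ethyl-4-(methoxymethoxy)-5-methyl-2H-pyran-2-one
Product: 39 3-{[(2R)-4,6-dihydroxy-5-[(2R)-2-methylbutanoyl]-2-(prop-1-en-2-yl)-2,3-dihydro-1-benzofuran-7-yl]methyl}-6-ethyl-4-hydroxy-5-methyl-2H-pyran-2-one
Conditions: MgBr2·OEt2 (excess), toluene/Et2O, rt to 40 °C; cold dilute HCl work-up
Reagents that add atoms: none
Why: Chelation-assisted ether cleavage: MgBr2 bound between the C5 carbonyl and the ortho benzyl ether lets bromide remove the benzyl group, and the same reagent cleaves acetal-type methoxymethyl esters, here the vinylogous one on the pyranone, under conditions mild enough for the isopropenyl group and the ketone α-centre.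

**Compound list**

1 | 3-pentanone | CCC(=O)CC | starting material
2 | malonyl dichloride | ClC(=O)CC(=O)Cl | starting material
3 | 4-methyl-3,5-dioxoheptanoyl chloride | CCC(=O)C(C)C(=O)CC(=O)Cl | intermediate
4 | 6-ethyl-4-hydroxy-5-methyl-2H-pyran-2-one | CCc1oc(=O)cc(O)c1C | intermediate
5 | 6-ethyl-4-hydroxy-5-methyl-3-(prop-2-en-1-yl)-2H-pyran-2-one | CCc1oc(=O)c(CC=C)c(O)c1C | intermediate
6 | 6-ethyl-4-(methoxymethoxy)-5-methyl-3-(prop-2-en-1-yl)-2H-pyran-2-one | CCc1oc(=O)c(CC=C)c(OCOC)c1C | intermediate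
7 | 3-[3-(9-borabicyclo[3.3.1]nonan-9-yl)propyl]-6-ethyl-4-(methoxymethoxy)-5-methyl-2H-pyran-2-one | CCc1oc(=O)c(CCCB2C3CCCC2CCC3)c(OCOC)c1C | intermediate
8 | 6-ethyl-3-(3-hydroxypropyl)-4-(methoxymethoxy)-5-methyl-2H-pyran-2-one | CCc1oc(=O)c(CCCO)c(OCOC)c1C | intermediate
9 | 3-[6-ethyl-4-(methoxymethoxy)-5-methyl-2-oxo-2H-pyran-3-yl]propanal | CCc1oc(=O)c(CCC=O)c(OCOC)c1C | intermediate
10 | 3-[6-ethyl-4-(methoxymethoxy)-5-methyl-2-oxo-2H-pyran-3-yl]propanoic acid | CCc1oc(=O)c(CCC(=O)O)c(OCOC)c1C | intermediate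
11 | benzyl alcohol | OCc1ccccc1 | starting material
12 | benzyl (E)-1,2-dichloroethenyl ether | Cl/C=C(/Cl)OCc1ccccc1 | intermediate
13 | lithium benzyloxyacetylide | [Li]C#COCc1ccccc1 | intermediate
14 | (benzyloxy)ethyne | C#COCc1ccccc1 | intermediate
15 | 3-[6-ethyl-4-(methoxymethoxy)-5-methyl-2-oxo-2H-pyran-3-yl]propanoyl chloride | CCc1oc(=O)c(CCC(=O)Cl)c(OCOC)c1C | intermediate
16 | 3-[6-ethyl-4-(methoxymethoxy)-5-methyl-2-oxo-2H-pyran-3-yl]prop-1-en-1-one (ketene) | CCc1oc(=O)c(CC=C=O)c(OCOC)c1C | intermediate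
17 | 3-(benzyloxy)-4-{[6-ethyl-4-(methoxymethoxy)-5-methyl-2-oxo-2H-pyran-3-yl]methyl}cyclobut-2-en-1-one (racemic) | O=C1C=C(OCc2ccccc2)C1Cc3c(OCOC)c(C)c(CC)oc3=O | intermediate
18 | 4-methylpent-3-enoic acid | CC(C)=CCC(=O)O | starting material
19 | ethyl 4-methylpent-3-enoate | CCOC(=O)CC=C(C)C | intermediate
20 | lithium 1,1-dibromo-5-methylhexa-1,4-dien-2-olate | CC(C)=CCC([O-])=C(Br)Br.[Li+] | intermediate
21 | lithium 5-methylhex-4-en-1-yn-1-olate | CC(C)=CCC#C[O-].[Li+] | intermediate
22 | triisopropyl[(5-methylhex-4-en-1-yn-1-yl)oxy]silane | CC(C)=CCC#CO[Si](C(C)C)(C(C)C)C(C)C | intermediate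
23 | (3Z)-3-(benzyloxy)-5-[6-ethyl-4-(methoxymethoxy)-5-methyl-2-oxo-2H-pyran-3-yl]penta-1,3-dien-1-one (vinylketene) | O=C=C/C(OCc1ccccc1)=C/Cc2c(OCOC)c(C)c(CC)oc2=O | intermediate
24 | 4-{1-(benzyloxy)-3-[6-ethyl-4-(methoxymethoxy)-5-methyl-2-oxo-2H-pyran-3-yl]prop-1-en-1-yl}-2-(3-methylbut-2-en-1-yl)-3-(triisopropylsilyloxy)cyclobut-2-en-1-one | O=C1C(CC=C(C)C)=C(O[Si](C(C)C)(C(C)C)C(C)C)C1C(OCc2ccccc2)=CCc3c(OCOC)c(C)c(CC)oc3=O | intermediate
25 | 5-(benzyloxy)-7-[6-ethyl-4-(methoxymethoxy)-5-methyl-2-oxo-2H-pyran-3-yl]-2-(3-methylbut-2-en-1-yl)-3-(triisopropylsilyloxy)hepta-1,3,5-trien-1-one (dienylketene) | O=C=C(CC=C(C)C)C(O[Si](C(C)C)(C(C)C)C(C)C)=CC(OCc1ccccc1)=CCc2c(OCOC)c(C)c(CC)oc2=O | intermediate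
26 | 5-(benzyloxy)-6-{[6-ethyl-4-(methoxymethoxy)-5-methyl-2-oxo-2H-pyran-3-yl]methyl}-2-(3-methylbut-2-en-1-yl)-3-(triisopropylsilyloxy)cyclohexa-2,4-dien-1-one | O=C1C(CC=C(C)C)=C(O[Si](C(C)C)(C(C)C)C(C)C)C=C(OCc2ccccc2)C1Cc3c(OCOC)c(C)c(CC)oc3=O | intermediate
27 | 3-{[6-(benzyloxy)-2-hydroxy-3-(3-methylbut-2-en-1-yl)-4-(triisopropylsilyloxy)phenyl]methyl}-6-ethyl-4-(methoxymethoxy)-5-methyl-2H-pyran-2-one | Oc1c(CC=C(C)C)c(O[Si](C(C)C)(C(C)C)C(C)C)cc(OCc2ccccc2)c1Cc3c(OCOC)c(C)c(CC)oc3=O | intermediate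
28 | 3-(benzyloxy)-2-{[6-ethyl-4-(methoxymethoxy)-5-methyl-2-oxo-2H-pyran-3-yl]methyl}-6-(3-methylbut-2-en-1-yl)-5-(triisopropylsilyloxy)phenyl acetate | CC(=O)Oc1c(CC=C(C)C)c(O[Si](C(C)C)(C(C)C)C(C)C)cc(OCc2ccccc2)c1Cc3c(OCOC)c(C)c(CC)oc3=O | intermediate
29 | 3-(benzyloxy)-6-{[(2S)-3,3-dimethyloxiran-2-yl]methyl}-2-{[6-ethyl-4-(methoxymethoxy)-5-methyl-2-oxo-2H-pyran-3-yl]methyl}-5-(triisopropylsilyloxy)phenyl acetate | CC(=O)Oc1c(C[C@@H]2OC2(C)C)c(O[Si](C(C)C)(C(C)C)C(C)C)cc(OCc3ccccc3)c1Cc4c(OCOC)c(C)c(CC)oc4=O | intermediate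
30 | 3-{[6-(benzyloxy)-3-{[(2S)-3,3-dimethyloxiran-2-yl]methyl}-2-hydroxy-4-(triisopropylsilyloxy)phenyl]methyl}-6-ethyl-4-(methoxymethoxy)-5-methyl-2H-pyran-2-one | Oc1c(C[C@@H]2OC2(C)C)c(O[Si](C(C)C)(C(C)C)C(C)C)cc(OCc3ccccc3)c1Cc4c(OCOC)c(C)c(CC)oc4=O | intermediate
31 | 3-{[(2R)-6-(benzyloxy)-2-(2-hydroxypropan-2-yl)-4-(triisopropylsilyloxy)-2,3-dihydro-1-benzofuran-7-yl]methyl}-6-ethyl-4-(methoxymethoxy)-5-methyl-2H-pyran-2-one | CC(C)(O)[C@H]1Cc2c(O[Si](C(C)C)(C(C)C)C(C)C)cc(OCc3ccccc3)c(Cc4c(OCOC)c(C)c(CC)oc4=O)c2O1 | intermediate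
32 | triethylammonium salt of the N-(methoxycarbonyl)sulfamate ester of 31 | CC[NH+](CC)CC.COC(=O)[N-]S(=O)(=O)OC(C)(C)[C@H]1Cc2c(O[Si](C(C)C)(C(C)C)C(C)C)cc(OCc3ccccc3)c(Cc4c(OCOC)c(C)c(CC)oc4=O)c2O1 | intermediate
33 | 3-{[(2R)-6-(benzyloxy)-2-(prop-1-en-2-yl)-4-(triisopropylsilyloxy)-2,3-dihydro-1-benzofuran-7-yl]methyl}-6-ethyl-4-(methoxymethoxy)-5-methyl-2H-pyran-2-one | C=C(C)[C@H]1Cc2c(O[Si](C(C)C)(C(C)C)C(C)C)cc(OCc3ccccc3)c(Cc4c(OCOC)c(C)c(CC)oc4=O)c2O1 | intermediate
34 | 3-{[(2R)-6-(benzyloxy)-4-hydroxy-2-(prop-1-en-2-yl)-2,3-dihydro-1-benzofuran-7-yl]methyl}-6-ethyl-4-(methoxymethoxy)-5-methyl-2H-pyran-2-one | C=C(C)[C@H]1Cc2c(O)cc(OCc3ccccc3)c(Cc4c(OCOC)c(C)c(CC)oc4=O)c2O1 | intermediate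
35 | (R)-2-methylbutanoic acid | OC(=O)[C@H](C)CC | starting material
36 | (R)-2-methylbutanoyl chloride | ClC(=O)[C@H](C)CC | intermediate
37 | bromomagnesium phenoxide of 34 | C=C(C)[C@H]1Cc2c(O[Mg]Br)cc(OCc3ccccc3)c(Cc4c(OCOC)c(C)c(CC)oc4=O)c2O1 | intermediate
38 | 3-{[(2R)-6-(benzyloxy)-4-hydroxy-5-[(2R)-2-methylbutanoyl]-2-(prop-1-en-2-yl)-2,3-dihydro-1-benzofuran-7-yl]methyl}-6-ethyl-4-(methoxymethoxy)-5-methyl-2H-pyran-2-one | C=C(C)[C@H]1Cc2c(O)c(C(=O)[C@H](C)CC)c(OCc3ccccc3)c(Cc4c(OCOC)c(C)c(CC)oc4=O)c2O1 | intermediate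
39 | 3-{[(2R)-4,6-dihydroxy-5-[(2R)-2-methylbutanoyl]-2-(prop-1-en-2-yl)-2,3-dihydro-1-benzofuran-7-yl]methyl}-6-ethyl-4-hydroxy-5-methyl-2H-pyran-2-one | C=C(C)[C@H]1Cc2c(O)c(C(=O)[C@H](C)CC)c(O)c(Cc3c(O)c(C)c(CC)oc3=O)c2O1 | target

**Step count**

Total steps: 18. Longest linear sequence: 14 steps (steps 1 to 5, 7, 10 to 15, 17 and 18, from 3-pentanone).

**Steps most likely to fail**

Step 10. The donor-substituted cyclobutenone may open only at temperatures where the vinylketene is diverted, by capture by the phenol already formed or by oligomerisation, or where the silyl group is lost. The fallback generates the same vinylketene at room temperature by photochemical Wolff rearrangement of an α-diazo enone, the diazo ketone form of this benzannulation. It sets out from 6 and comes back at vinylketene 23, and so at 27.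
- Lemieux–Johnson cleavage of 6 (OsO4 cat., NaIO4, 2,6-lutidine, dioxane/H2O) would give 2-[6-ethyl-4-(methoxymethoxy)-5-methyl-2-oxo-2H-pyran-3-yl]acetaldehyde F1.
- Horner–Wadsworth–Emmons olefination with ethyl 2-(benzyloxy)-2-(diethoxyphosphoryl)acetate (LiCl, i-Pr2NEt, MeCN) would give ethyl 2-(benzyloxy)-4-[6-ethyl-4-(methoxymethoxy)-5-methyl-2-oxo-2H-pyran-3-yl]but-2-enoate F2; its alkene geometry is of no consequence.
- LiOH in THF/H2O at 0 °C would give 2-(benzyloxy)-4-[6-ethyl-4-(methoxymethoxy)-5-methyl-2-oxo-2H-pyran-3-yl]but-2-enoic acid F3.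
- The mixed anhydride (isobutyl chloroformate, N-methylmorpholine) and diazomethane would give 3-(benzyloxy)-1-diazo-5-[6-ethyl-4-(methoxymethoxy)-5-methyl-2-oxo-2H-pyran-3-yl]pent-3-en-2-one F4.
- Irradiation of F4 at long wavelength, outside the pyranone absorption, in the presence of 22 should give 23, and gentle warming should complete the two electrocyclic steps to 27.

Step 7. Oligomerisation of the aldoketene, or sigmatropic decomposition of the benzyl ynol ether during the slow addition, may outrun the cycloaddition. The fallback sets out from ketene 16, generated from 10 as in step 7, and comes back at 17.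
- Ketene 16 would be trapped with commercially available, stable ethoxyethyne in large excess, giving racemic 3-ethoxy-4-{[6-ethyl-4-(methoxymethoxy)-5-methyl-2-oxo-2H-pyran-3-yl]methyl}cyclobut-2-en-1-one F5.
- The ethoxy group would then be exchanged for benzyloxy with benzyl alcohol 11 and catalytic sodium benzyloxide (NaOCH2Ph) in THF at 0 °C, returning to 17.
- Because this exchange runs by addition–elimination at C3 and not through the symmetric 1,3-dione, the pyranonylmethyl group should stay on C4.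

Step 17. The acid chloride may acylate the phenoxide oxygen and not C5, or react too slowly at the hindered carbon. The fallback replaces acylation by ortho-hydroxyalkylation of the same magnesium phenoxide and oxidation. It sets out from 34 (through 37) and from acid 35, and comes back at 38.
- LiAlH4 reduction of 35 would give (R)-2-methylbutan-1-ol F6.
- Oxidation with TEMPO/PhI(OAc)2 would give (R)-2-methylbutanal F7, used at once to limit enolisation.
- Addition of F7 to 37 in toluene should give 3-{[(2R)-6-(benzyloxy)-4-hydroxy-5-[(2R)-1-hydroxy-2-methylbutyl]-2-(prop-1-en-2-yl)-2,3-dihydro-1-benzofuran-7-yl]methyl}-6-ethyl-4-(methoxymethoxy)-5-methyl-2H-pyran-2-one F8 as a mixture at the carbinol carbon.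
- Oxidation of this benzylic alcohol with activated MnO2 in CH2Cl2 returns to 38.

**Further compounds**

F1 | step 10 | 2-[6-ethyl-4-(methoxymethoxy)-5-methyl-2-oxo-2H-pyran-3-yl]acetaldehyde | O=CCc1c(OCOC)c(C)c(CC)oc1=O
F2 | step 10 | ethyl 2-(benzyloxy)-4-[6-ethyl-4-(methoxymethoxy)-5-methyl-2-oxo-2H-pyran-3-yl]but-2-enoate | CCOC(=O)C(OCc1ccccc1)=CCc2c(OCOC)c(C)c(CC)oc2=O
F3 | step 10 | 2-(benzyloxy)-4-[6-ethyl-4-(methoxymethoxy)-5-methyl-2-oxo-2H-pyran-3-yl]but-2-enoic acid | OC(=O)C(OCc1ccccc1)=CCc2c(OCOC)c(C)c(CC)oc2=O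
F4 | step 10 | 3-(benzyloxy)-1-diazo-5-[6-ethyl-4-(methoxymethoxy)-5-methyl-2-oxo-2H-pyran-3-yl]pent-3-en-2-one | [N-]=[N+]=CC(=O)C(OCc1ccccc1)=CCc2c(OCOC)c(C)c(CC)oc2=O
F5 | step 7 | 3-ethoxy-4-{[6-ethyl-4-(methoxymethoxy)-5-methyl-2-oxo-2H-pyran-3-yl]methyl}cyclobut-2-en-1-one (racemic) | O=C1C=C(OCC)C1Cc2c(OCOC)c(C)c(CC)oc2=O
F6 | step 17 | (R)-2-methylbutan-1-ol | OC[C@H](C)CC
F7 | step 17 | (R)-2-methylbutanal | O=C[C@H](C)CC
F8 | step 17 | 3-{[(2R)-6-(benzyloxy)-4-hydroxy-5-[(2R)-1-hydroxy-2-methylbutyl]-2-(prop-1-en-2-yl)-2,3-dihydro-1-benzofuran-7-yl]methyl}-6-ethyl-4-(methoxymethoxy)-5-methyl-2H-pyran-2-one | C=C(C)[C@H]1Cc2c(O)c(C(O)[C@H](C)CC)c(OCc3ccccc3)c(Cc4c(OCOC)c(C)c(CC)oc4=O)c2O1
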